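**Plan** (labdane numbering C1–C20 is used for all ring compounds)

- Cuts: the two acetates; the C9–C11 bond (side chain C11–C16 as a Grignard fragment from methyl (R)-glycerate acetonide); then C1–C10 and C3–C4 of ring A together, which leaves (R)-carvone as ring B plus a propane-1,3-diyl linchpin.
- Enabling feature: in 6-methylcarvone, C10 (the α′-carbon of the C9 ketone) and C4 (the internal carbon of the isopropenyl group on C5) sit 1,3 to each other across C5. C10 reacts as a dienolate nucleophile and C4 as a tertiary radical after hydrogen-atom transfer to its =CH2, so one I(CH2)3I unit can close ring A in one flask and create both quaternary carbons and the gem-dimethyl group.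
- Forward order: ring B (carvone) → C10 methylation → ring A annulation → side chain added to the C9 carbonyl → oxidative, then reductive allylic transposition to restore C7=C8 and install 9-H → acetonide off, acetates on.
- Stereochemistry: C5 from (R)-carvone; C10 by enolate alkylation anti to the isopropenyl group (stereoconvergent, gives the trans ring fusion); C9 by suprafacial hydrogen delivery from an allylic diazene on the α face; C14 from the glycerate.

Key step: step 2

Step 1
Reactants: 1 (R)-(−)-carvone
Product: 3 (5R)-2,6-dimethyl-5-(prop-1-en-2-yl)cyclohex-2-en-1-one (6-methylcarvone; both C6 epimers), via lithium dienolate C10H13OLi 2 (not isolated)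
Conditions: LiN(i-Pr)2, THF, −78 °C; MeI, −78 to −20 °C
Reagents that add atoms: iodomethane, CI
Why: Kinetic enolate alkylation: LiN(i-Pr)2 removes a proton from the only sp3 α-carbon (C6 of carvone, the future C10) to give the cross-conjugated dienolate, which is C-methylated; the epimer ratio at this carbon does not matter because it is made planar again in step 2.

Step 2
Reactants: 3 (5R)-6-methylcarvone (both C6 epimers); 4 1,3-diiodopropane
Product: 7 (4aS,8aS)-2,5,5,8a-tetramethyl-4a,5,6,7,8,8a-hexahydronaphthalen-1(4H)-one, via lithium dienolate C11H15OLi 5 (not isolated), via iodo ketone 6 (not isolated)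
Conditions: LiN(i-Pr)2, THF, −78 °C; 4 (4 equiv), −78 °C to rt; THF, HN(i-Pr)2 and excess 4 removed in vacuo; then Mn(C11H19O2)3 (20 mol %), Ni(C5H7O2)2 (10 mol %), PhSiH3, K2CO3, (CF3)2CHOH, ClCH2CH2Cl (0.01 M), rt
Reagents that add atoms: none
Why: Proposed new method: in stage one the cross-conjugated lithium dienolate 5 is C-alkylated by 4 (enolate alkylation); planar C10 erases the epimer mixture of 3 and the electrophile enters anti to the neighbouring C5 isopropenyl group, so C10 is set S with its methyl cis to that group from either epimer (substrate control, stereoconvergent). In stage two a manganese hydride made from PhSiH3 transfers a hydrogen atom to the terminal CH2 of the isopropenyl group, the tertiary C4 radical and the C3–I terminus are united at one nickel centre (radical capture and oxidative addition in either order), and C(sp3)–C(sp3) reductive elimination forms C3–C4 and with it the gem-dimethyl quaternary carbon. The closest known reaction type is the intermolecular manganese/nickel dual-catalytic Markovnikov hydroalkylation of 1,1-disubstituted alkenes with primary alkyl iodides, which builds quaternary carbons; what is new is the ring-closing use and its telescoping with the alkylation. Ring A closes as a six-membered ring through a seven-membered dialkylnickelacycle, and the trans ring fusion is already fixed in stage one because C4 is not stereogenic. The step needs hydrogen-atom transfer to the electron-rich 1,1-disubstituted alkene in preference to the electron-poor trisubstituted enone C7=C8, and ring closure in preference to simple reduction or intermolecular coupling of the radical; the polarity of the metal hydride, high dilution and removal of excess 4 before stage two are expected to secure this.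

Step 3
Reactants: 8 methyl (4R)-2,2-dimethyl-1,3-dioxolane-4-carboxylate
Product: 9 1-[(4R)-2,2-dimethyl-1,3-dioxolan-4-yl]cyclopropan-1-ol
Conditions: EtMgBr (2.4 equiv), Ti(Oi-Pr)4 (20 mol %), THF, 0 °C to rt; aqueous work-up
Reagents that add atoms: ethylmagnesium bromide, CC[Mg]Br
Why: Kulinkovich cyclopropanation: the titanacyclopropane formed from EtMgBr and Ti(Oi-Pr)4 adds twice to the ester carbonyl as a 1,2-dicarbanion equivalent, so the ester carbon becomes the future C13 carrying C11 and C12, and the α-alkoxy stereocentre (future C14) is not touched.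

Step 4
Reactants: 9 1-[(4R)-2,2-dimethyl-1,3-dioxolan-4-yl]cyclopropan-1-ol
Product: 10 3-bromo-1-[(4R)-2,2-dimethyl-1,3-dioxolan-4-yl]propan-1-one
Conditions: N-bromosuccinimide, CH2Cl2, 0 °C, dark
Reagents that add atoms: N-bromosuccinimide, O=C1CCC(=O)N1Br
Why: Electrophilic ring opening of a cyclopropanol (homoenol reactivity): bromine transfer from N-bromosuccinimide cleaves a strained C–C bond to give the β-bromo ketone, the two ring CH2 groups being equivalent so that only one product is possible, and the neutral conditions spare the acetonide and the α-stereocentre.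

Step 5
Reactants: 10 3-bromo-1-[(4R)-2,2-dimethyl-1,3-dioxolan-4-yl]propan-1-one
Product: 11 (4S)-4-(4-bromobut-1-en-2-yl)-2,2-dimethyl-1,3-dioxolane
Conditions: Zn, CH2Br2, TiCl4, THF (reagent preformed at 0–5 °C); then 10, CH2Cl2, rt
Reagents that add atoms: dibromomethane, BrCBr
Why: Takai–Lombardo methylenation: the non-basic titanium methylidene reagent converts the ketone into the C13=C16 alkene without E1cB loss of HBr or epimerisation at the α-alkoxy carbon, whose descriptor changes from R to S only through the priority rules.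

Step 6
Reactants: 11 (4S)-4-(4-bromobut-1-en-2-yl)-2,2-dimethyl-1,3-dioxolane; 7 (4aS,8aS)-2,5,5,8a-tetramethyl-4a,5,6,7,8,8a-hexahydronaphthalen-1(4H)-one
Product: 13 (5S,10S,14S)-14,15-(isopropylidenedioxy)labda-7,13(16)-dien-9-ol as either C9 epimer, via Grignard reagent C9H15O2MgBr 12 (not isolated)
Conditions: 11 (1.5 equiv), Mg, THF, rt; LaCl3·2LiCl (1.5 equiv), then 7, THF, 0 °C to rt; aqueous work-up
Reagents that add atoms: none
Why: Grignard formation followed by LaCl3·2LiCl-promoted 1,2-addition to a hindered enone that has no α′-hydrogen: the lanthanum salt raises carbonyl electrophilicity and suppresses γ-deprotonation and β-hydride reduction, and the configuration of the new carbinol carbon C9 is of no consequence because it is erased in step 7.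

Step 7
Reactants: 13 (5S,10S,14S)-14,15-(isopropylidenedioxy)labda-7,13(16)-dien-9-ol
Product: 14 (5S,10S,14S)-14,15-(isopropylidenedioxy)labda-8,13(16)-dien-7-one
Conditions: C5H5NH[CrO3Cl] (pyridinium chlorochromate, 3 equiv), 4 Å molecular sieves, CH2Cl2, rt
Reagents that add atoms: none
Why: Babler–Dauben oxidative 1,3-transposition: the tertiary allylic chromate ester rearranges by a [3,3] shift to the C7 chromate, which is oxidised to the β,β-disubstituted enone, so that oxygen moves from C9 to C7 and the alkene to C8=C9.

Step 8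
Reactants: 14 (5S,10S,14S)-14,15-(isopropylidenedioxy)labda-8,13(16)-dien-7-one
Product: 15 (5S,7S,10S,14S)-14,15-(isopropylidenedioxy)labda-8,13(16)-dien-7-ol (7β-OH)
Conditions: NaBH4, CeCl3·7H2O, MeOH, −40 °C
Reagents that add atoms: none
Why: Luche 1,2-reduction: the small cerium-modified borohydride should attack the half-chair enone axially from the α face, opposite to the β-oriented C10 methyl group, to give the pseudo-equatorial 7β-alcohol (7S).

Step 9
Reactants: 15 (5S,7S,10S,14S)-14,15-(isopropylidenedioxy)labda-8,13(16)-dien-7-ol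
Product: 18 (5S,9S,10S,14S)-14,15-(isopropylidenedioxy)labda-7,13(16)-diene, via sulfonyl hydrazide 16 (not isolated), via allylic diazene 17 (not isolated)
Conditions: 2-nitrobenzenesulfonylhydrazide (NBSH), PPh3, diethyl azodicarboxylate, N-methylmorpholine, −30 °C; then rt
Reagents that add atoms: none
Why: Reductive 1,3-allylic transposition through an allylic diazene: Mitsunobu displacement by NBSH inverts C7 and places nitrogen on the α face, loss of 2-nitrobenzenesulfinic acid gives the diazene, and its retro-ene extrusion of N2 delivers hydrogen suprafacially to C9 from the α face, which sets 9S (9α-H) and moves the alkene to C7=C8.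

Step 10
Reactants: 18 (5S,9S,10S,14S)-14,15-(isopropylidenedioxy)labda-7,13(16)-diene
Product: 19 (5S,9S,10S,14S)-labda-7,13(16)-diene-14,15-diol
Conditions: AcOH/H2O (4:1), 40 °C
Reagents that add atoms: none
Why: Acid-catalysed acetal hydrolysis under mild conditions that should leave the allylic diol and both alkenes in place; no stereocentre is affected.

Step 11
Reactants: 19 (5S,9S,10S,14S)-labda-7,13(16)-diene-14,15-diol
Product: 20 (5S,9S,10S,14S)-labda-7,13(16)-diene-14,15-diyl diacetate
Conditions: Ac2O, pyridine, DMAP (cat.), CH2Cl2, 0 °C to rt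
Reagents that add atoms: acetic anhydride, CC(=O)OC(C)=O
Why: DMAP-catalysed acylation of the primary and the secondary allylic hydroxyl groups; no stereocentre is affected.

**Compound list**

1 | (R)-(−)-carvone, (5R)-2-methyl-5-(prop-1-en-2-yl)cyclohex-2-en-1-one | C=C(C)[C@@H]1CC=C(C)C(=O)C1 | starting material
2 | lithium dienolate of 1, C10H13OLi (deprotonated at C6 of carvone) | C=C(C)[C@@H]1CC=C(C)C([O-])=C1.[Li+] | intermediate
3 | (5R)-2,6-dimethyl-5-(prop-1-en-2-yl)cyclohex-2-en-1-one (6-methylcarvone; both C6 epimers) | C=C(C)[C@@H]1CC=C(C)C(=O)C1C | intermediate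
4 | 1,3-diiodopropane | ICCCI | starting material
5 | lithium dienolate of 3, C11H15OLi | C=C(C)[C@@H]1CC=C(C)C([O-])=C1C.[Li+] | intermediate
6 | (5S,6S)-6-(3-iodopropyl)-2,6-dimethyl-5-(prop-1-en-2-yl)cyclohex-2-en-1-one | C=C(C)[C@@H]1CC=C(C)C(=O)[C@@]1(C)CCCI | intermediate
7 | (4aS,8aS)-2,5,5,8a-tetramethyl-4a,5,6,7,8,8a-hexahydronaphthalen-1(4H)-one (trans-fused; 5α-H, 10β-CH3) | O=C1C(C)=CC[C@H]2C(C)(C)CCC[C@]12C | intermediate
8 | methyl (4R)-2,2-dimethyl-1,3-dioxolane-4-carboxylate | COC(=O)[C@H]1COC(C)(C)O1 | starting material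
9 | 1-[(4R)-2,2-dimethyl-1,3-dioxolan-4-yl]cyclopropan-1-ol | OC1(CC1)[C@H]1COC(C)(C)O1 | intermediate
10 | 3-bromo-1-[(4R)-2,2-dimethyl-1,3-dioxolan-4-yl]propan-1-one | BrCCC(=O)[C@H]1COC(C)(C)O1 | intermediate
11 | (4S)-4-(4-bromobut-1-en-2-yl)-2,2-dimethyl-1,3-dioxolane | BrCCC(=C)[C@H]1COC(C)(C)O1 | intermediate
12 | {3-[(4S)-2,2-dimethyl-1,3-dioxolan-4-yl]but-3-en-1-yl}magnesium bromide, C9H15O2MgBr | Br[Mg]CCC(=C)[C@H]1COC(C)(C)O1 | intermediate
13 | (5S,10S,14S)-14,15-(isopropylidenedioxy)labda-7,13(16)-dien-9-ol (5α-H, 10β-CH3; either C9 epimer) | CC1=CC[C@H]2C(C)(C)CCC[C@]2(C)C1(O)CCC(=C)[C@H]1COC(C)(C)O1 | intermediate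
14 | (5S,10S,14S)-14,15-(isopropylidenedioxy)labda-8,13(16)-dien-7-one | O=C1C[C@H]2C(C)(C)CCC[C@]2(C)C(CCC(=C)[C@H]3COC(C)(C)O3)=C1C | intermediate
15 | (5S,7S,10S,14S)-14,15-(isopropylidenedioxy)labda-8,13(16)-dien-7-ol (7β-OH) | O[C@H]1C[C@H]2C(C)(C)CCC[C@]2(C)C(CCC(=C)[C@H]3COC(C)(C)O3)=C1C | intermediate
16 | N-[(5S,7R,10S,14S)-14,15-(isopropylidenedioxy)labda-8,13(16)-dien-7-yl]-N-(2-nitrophenylsulfonyl)hydrazine (nitrogen on the α face of C7) | NN([C@@H]1C[C@H]2C(C)(C)CCC[C@]2(C)C(CCC(=C)[C@H]3COC(C)(C)O3)=C1C)S(=O)(=O)c1ccccc1[N+](=O)[O-] | intermediate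
17 | (5S,7R,10S,14S)-14,15-(isopropylidenedioxy)labda-8,13(16)-dien-7-yldiazene (7α-N=NH) | N=N[C@@H]1C[C@H]2C(C)(C)CCC[C@]2(C)C(CCC(=C)[C@H]3COC(C)(C)O3)=C1C | intermediate
18 | (5S,9S,10S,14S)-14,15-(isopropylidenedioxy)labda-7,13(16)-diene | C=C(CC[C@H]1C(C)=CC[C@H]2C(C)(C)CCC[C@]12C)[C@H]1COC(C)(C)O1 | intermediate
19 | (5S,9S,10S,14S)-labda-7,13(16)-diene-14,15-diol | C=C(CC[C@H]1C(C)=CC[C@H]2C(C)(C)CCC[C@]12C)[C@@H](CO)O | intermediate
20 | (5S,9S,10S,14S)-labda-7,13(16)-diene-14,15-diyl diacetate (CNP0289003.1) | C=C(CC[C@H]1C(C)=CC[C@H]2C(C)(C)CCC[C@]12C)[C@@H](COC(C)=O)OC(C)=O | target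

**Step count and risks**

Total steps: 11. Longest linear sequence: 9 steps (from 8 through steps 3, 4, 5, 6, 7, 8, 9, 10 and 11); the carvone branch has 8 steps.

Steps most likely to fail:

1. Step 2 (proposed new method). The tertiary radical may take up a second hydrogen atom (net hydrogenation of the isopropenyl group) or couple between molecules (oligomerisation), because radical formation and nickel insertion need not occur in the same molecule. Hydrogen-atom transfer may also reach the enone, and lithium salts or amine carried over from stage one may deactivate the nickel catalyst. Fallback with known chemistry, setting out from 3: the lithium dienolate would be alkylated with (Z)-3-bromo-1-iodoprop-1-ene, again anti to the isopropenyl group, to give the vinyl iodide (5S,6S)-6-[(2Z)-3-iodoprop-2-en-1-yl]-2,6-dimethyl-5-(prop-1-en-2-yl)cyclohex-2-en-1-one F1. An intramolecular reductive Heck reaction (Pd(OAc)2, PPh3, HCO2Na, Et4NCl, DMF, 80 °C) would close ring A in the 6-exo mode at C4; the neopentyl palladium intermediate has no β-hydrogen and is reduced by formate, which gives the dienone (4aS,8aS)-2,5,5,8a-tetramethyl-4a,5,8,8a-tetrahydronaphthalen-1(4H)-one F2. Selective hydrogenation of the cis-disubstituted ring A alkene with RhCl(PPh3)3 and H2, which should spare the trisubstituted enone, returns to the route at 7.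

2. Step 6. Deprotonation at the γ-position (C6), β-hydride transfer from the Grignard reagent (carbonyl reduction) or conjugate addition at C7 may outrun 1,2-addition at the hindered C9 carbonyl. Fallback, setting out from 7: γ-deprotonation with LiN(i-Pr)2 and O-sulfonylation with PhNTf2 would give the dienyl triflate (4aS,8aS)-2,5,5,8a-tetramethyl-4a,5,6,7,8,8a-hexahydronaphthalen-1-yl trifluoromethanesulfonate F3. Transmetalation of 12 with ZnCl2 would give {3-[(4S)-2,2-dimethyl-1,3-dioxolan-4-yl]but-3-en-1-yl}zinc chloride F4, and Negishi coupling of F3 with F4 (PdCl2[Fe(C5H4PPh2)2], THF) would give (14S)-14,15-(isopropylidenedioxy)labda-6,8,13(16)-triene F5. A 1,4-hydrogenation of the homoannular diene catalysed by (C10H8)Cr(CO)3 under H2 should add hydrogen to C6 and C9 from the less hindered α face and leave the C7=C8 alkene; this returns to the route at 18 and bypasses steps 7 to 9.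

3. Step 9. Mitsunobu activation of the hindered secondary allylic alcohol may lead to elimination to a diene or to allylic scrambling, so that nitrogen is not placed cleanly on the α face and the facial fidelity of hydrogen transfer to C9 is lost. Fallback, setting out from 15: formylation (HCO2H, Ac2O, pyridine) would give (7S,14S)-14,15-(isopropylidenedioxy)labda-8,13(16)-dien-7-yl formate F6. Palladium-catalysed hydrogenolysis of the allylic formate (Pd(OAc)2, P(n-Bu)3, dioxane, heat) ionises with inversion, puts palladium on the α face, and after decarboxylation delivers hydride to the more substituted allyl terminus C9 from that face; this returns to the route at 18.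

Further compounds
F1 | step 2 | (5S,6S)-6-[(2Z)-3-iodoprop-2-en-1-yl]-2,6-dimethyl-5-(prop-1-en-2-yl)cyclohex-2-en-1-one | C=C(C)[C@@H]1CC=C(C)C(=O)[C@@]1(C)C/C=C\I
F2 | step 2 | (4aS,8aS)-2,5,5,8a-tetramethyl-4a,5,8,8a-tetrahydronaphthalen-1(4H)-one | O=C1C(C)=CC[C@H]2C(C)(C)C=CC[C@]12C
F3 | step 6 | (4aS,8aS)-2,5,5,8a-tetramethyl-4a,5,6,7,8,8a-hexahydronaphthalen-1-yl trifluoromethanesulfonate | O=S(=O)(OC1=C(C)C=C[C@H]2C(C)(C)CCC[C@]12C)C(F)(F)F
F4 | step 6 | {3-[(4S)-2,2-dimethyl-1,3-dioxolan-4-yl]but-3-en-1-yl}zinc chloride, C9H15O2ZnCl | Cl[Zn]CCC(=C)[C@H]1COC(C)(C)O1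
F5 | step 6 | (5S,10S,14S)-14,15-(isopropylidenedioxy)labda-6,8,13(16)-triene | C=C(CCC1=C(C)C=C[C@H]2C(C)(C)CCC[C@]12C)[C@H]1COC(C)(C)O1
F6 | step 9 | (5S,7S,10S,14S)-14,15-(isopropylidenedioxy)labda-8,13(16)-dien-7-yl formate | O=CO[C@H]1C[C@H]2C(C)(C)CCC[C@]2(C)C(CCC(=C)[C@H]3COC(C)(C)O3)=C1C
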